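If a substrate leaves by a first-order and a second-order way at once, I first ask at what concentration the two ways are level.

| flask | substrate | remark | time |
|---|---|---|---|
| epsilon | 0.15 M | run made earlier |  |
| alpha | 2.3 M | run made earlier |  |
| Friday's | 0.20 M |  | 2.0 min |
| Wednesday's | 0.40 M |  | 2.0 min |
| Thursday's | 0.80 M |  | 2.0 min |
| Tuesday's | 1.5 M |  | 2.0 min |
| Sunday's | 3.0 M |  | 2.0 min |

| run | time / s | single ring / % | open dimer / % |
|---|---|---|---|
| epsilon | 10.0 | 10.6 | 16.2 |
| epsilon | 12.0 | 11.6 | 17.8 |
| epsilon | 20.0 | 16.6 | 19.9 |
| epsilon | 30.0 | 20.2 | 18.8 |
| epsilon | 50.0 | 25.9 | 15.3 |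
| epsilon | 80.0 | 29.8 | 9.1 |
| alpha | 10.0 | 4.5 | 48.1 |
| alpha | 12.0 | 5.2 | 46.0 |
| alpha | 20.0 | 4.1 | 38.0 |
| alpha | 30.0 | 5.5 | 29.4 |
| alpha | 50.0 | 5.8 | 17.6 |
| alpha | 80.0 | 5.9 | 8.3 |

(standard deviation of a reading: 0.5 percentage points)

- percent here means substrate units held: one open dimer or ring dimer counts as two
- percent here means substrate units held: one open trimer counts as three
- the numbers in the tables scatter with a standard deviation of 0.5 percentage points
- on the list of suspects stand: substrate -> single ring; 2 substrate -> open dimer; substrate + open dimer -> open trimer; open dimer -> ring dimer; single ring <-> isomer of the product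
- "hardly changes" means that all values lie within two and a half points (for a concentration: within two and a half percent of the largest)

- share of single ring in all that became single ring or open dimer or open trimer or ring dimer or isomer of the product for Friday's, Wednesday's, Thursday's, Tuesday's, Sunday's, in this order
- the shape of the row from first to last (rises, then falls / hardly changes / rises all the way / falls, then rises / falls all the way)

Which way wins at the start? Early on, the units made as single ring over those made as open dimer should equal a fixed concentration divided by the mean c substrate. So I replace the falling curve by its mean and take the standing readings for the units made. At 10.0 s in the epsilon run the readings are 10.6% and 16.2%, the mean c substrate is about 0.130 M, and this gives 0.0850 M. I call this c×, the crossover concentration: the c substrate at which substrate enters single ring as fast as open dimer. The reading at 12.0 s gives 0.0834 M.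

How far above c× do the flasks start? Friday's charge is 2.35 times c× and Sunday's 35.3 times, so in both the open dimer leads at first.

What reaches the ring side? Taking these two ways by themselves, averaging the local selectivity over the whole fall of substrate gives the natural logarithm of one plus q, over q, where q is the charge over c×. That is 51.4% for Friday's flask and 10.2% for Sunday's. The alpha run's last single ring reading, 5.9%, is 0.479 of its own such yield. Applying that factor, I expect 24.6% for Friday's flask and 4.87% for Sunday's, with the row falling.

The forecast gives 29%, 19.5%, 12.5%, 8.2%, 4.9%, and so falls all the way: “The share falls steadily with concentration”. My Friday's figure is lower.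

The flasks give 31.1%, 21.7%, 14.0%, 8.82%, 4.95%: falls all the way.

    substrate → single ring (k = 0.0150 s⁻¹)
    2 substrate → open dimer (k = 0.0910 L mol⁻¹ s⁻¹)
    substrate + open dimer → open trimer (k = 0.0440 L mol⁻¹ s⁻¹)
    open dimer → ring dimer (k = 0.0240 s⁻¹)
    single ring ⇌ isomer of the product (K = 0.530, k = 0.0400 s⁻¹)

At 0.395 min in Friday's flask, substrate goes into single ring 1.0 times as fast as into open dimer, and c× as read is 42.5% of Friday's charge. In Sunday's flask c× is 2.83% of the charge, substrate is already down to 0.936% at 1.00 min, and single ring stands at 4.94% at 2.00 min.

The readings stem from a simulated flask with made-up constants; the scatter is artificial.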